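**Assumption:** 4,5-dibromocatechol, tert-butyl 2-methylbut-3-en-2-yl carbonate and tributyl(prenyl)stannane are treated as catalogue compounds. The single stereocentre of the target (oxirane CH) is (R).

## Retrosynthetic overview

1. Target ⇐ its tetrakis(triisopropylsilyl) ether, by acetic-acid-buffered fluoride desilylation as the last step.
2. Key disconnection: the ring A aryl–CH2 bond of the propane tether. The N–H hydrazone of the ring B 3-arylpropanal serves as an alkyl carbanion equivalent and is coupled under nickel catalysis with the ring A aryl bromide, with loss of N2. Two normally electrophilic carbons are joined and no tether oxygen remains to be removed.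
3. Ring B aldehyde ⇐ 4,5-dibromocatechol: O-(1,1-dimethylallyl)ation and aromatic Claisen (ortho-prenyl), silylation, Shi epoxidation (sets R), site-selective Heck reaction with allyl alcohol at the less hindered bromide, Stille prenylation at the other bromide.
4. Ring A bromide ⇐ 4-bromoresorcinol: O-prenylation, aromatic Claisen (gives the 1,1-dimethylallyl group), silylation.
5. Ring order: both benzene rings are bought. The only ring formed is the oxirane (step 4), before the two halves are joined (step 10).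

## Route

Step 1
Reactants: 1 4,5-dibromobenzene-1,2-diol; 2 tert-butyl 2-methylbut-3-en-2-yl carbonate
Product: 3 4,5-dibromo-2-[(2-methylbut-3-en-2-yl)oxy]phenol
Conditions: Pd(PPh3)4 (2 mol %), 2 (1.05 equiv), 4 Å MS, THF, 0 °C
Reagents that add atoms: none
Why: Decarboxylative Tsuji–Trost etherification, in which the phenoxide attacks the 1,1-dimethyl-π-allyl palladium intermediate at its more substituted end under kinetic control to give the tertiary aryl ether; the catechol is symmetric, so only mono- versus bis-alkylation has to be controlled, and zerovalent palladium does not insert into the aryl bromides at 0 °C.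

Step 2
Reactants: 3 4,5-dibromo-2-[(2-methylbut-3-en-2-yl)oxy]phenol
Product: 4 4,5-dibromo-3-(3-methylbut-2-en-1-yl)benzene-1,2-diol
Conditions: PhMe, 110 °C, Ar
Reagents that add atoms: none
Why: Aromatic Claisen rearrangement ([3,3]) of the 1,1-dimethylallyl aryl ether places a linear prenyl group on the only free ortho carbon (the one next to a bromine) and re-aromatises to the catechol.

Step 3
Reactants: 4 4,5-dibromo-3-(3-methylbut-2-en-1-yl)benzene-1,2-diol
Product: 5 1,2-dibromo-3-(3-methylbut-2-en-1-yl)-4,5-bis(triisopropylsilyloxy)benzene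
Conditions: TIPSOTf (2.5 equiv), 2,6-lutidine, CH2Cl2, 0 °C to rt
Reagents that add atoms: triisopropylsilyl trifluoromethanesulfonate, CC(C)[Si](C(C)C)(C(C)C)OS(=O)(=O)C(F)(F)F
Why: Silylation with a silyl triflate caps both phenols, including the hindered one beside the prenyl group, as base-stable, fluoride-labile ethers that survive Oxone, palladium and nickel chemistry and allow a near-neutral final deprotection.

Step 4
Reactants: 5 1,2-dibromo-3-(3-methylbut-2-en-1-yl)-4,5-bis(triisopropylsilyloxy)benzene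
Product: 6 (2R)-2-{[2,3-dibromo-5,6-bis(triisopropylsilyloxy)phenyl]methyl}-3,3-dimethyloxirane
Conditions: D-fructose-derived Shi ketone (0.3 equiv), Oxone (2KHSO5·KHSO4·K2SO4), K2CO3, Bu4NHSO4, MeCN–CH2(OMe)2–aq. Na2B4O7 buffer (pH 10.5), 0 °C
Reagents that add atoms: potassium peroxymonosulfate (active part of Oxone), [K+].[O-]S(=O)(=O)OO
Why: Shi asymmetric epoxidation, in which the dioxirane of the D-fructose-derived ketone attacks the only trisubstituted alkene through the spiro transition state and gives the (R)-epoxide (about 90% ee expected for ArCH2CH=CMe2 olefins); this sets the sole stereocentre, which no later step can epimerise.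

Step 5
Reactants: 6 (2R)-2-{[2,3-dibromo-5,6-bis(triisopropylsilyloxy)phenyl]methyl}-3,3-dimethyloxirane; 7 prop-2-en-1-ol (allyl alcohol)
Product: 8 3-[2-bromo-3-{[(2R)-3,3-dimethyloxiran-2-yl]methyl}-4,5-bis(triisopropylsilyloxy)phenyl]propanal
Conditions: 7 (1.5 equiv), Pd(OAc)2 (5 mol %), P(o-tol)3 (10 mol %), NaHCO3, Bu4NCl, DMF, 90 °C
Reagents that add atoms: none
Why: Heck arylation of allyl alcohol with β-hydride elimination toward the carbinol carbon gives the 3-arylpropanal directly; oxidative addition is expected at the bromide with a single ortho neighbour (para to the twisted, weakly donating silyloxy group) rather than at the bromide wedged between Br and the benzylic CH2, and the mono-adduct is too hindered to react again.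

Step 6
Reactants: 8 3-[2-bromo-3-{[(2R)-3,3-dimethyloxiran-2-yl]methyl}-4,5-bis(triisopropylsilyloxy)phenyl]propanal; 9 tributyl(3-methylbut-2-en-1-yl)stannane
Product: 10 3-[3-{[(2R)-3,3-dimethyloxiran-2-yl]methyl}-2-(3-methylbut-2-en-1-yl)-4,5-bis(triisopropylsilyloxy)phenyl]propanal
Conditions: 9 (1.3 equiv), Pd(P(t-Bu)3)2 (5 mol %), PhMe, 100 °C
Reagents that add atoms: none
Why: Stille coupling with a bulky electron-rich phosphine activates the doubly ortho-substituted bromide, and reductive elimination from the allyl-palladium species occurs at the unhindered primary carbon to give the linear prenyl group; the fluoride-free, base-free conditions leave aldehyde, epoxide and silyl ethers intact.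

Step 7
Reactants: 11 4-bromobenzene-1,3-diol; 12 1-bromo-3-methylbut-2-ene (prenyl bromide)
Product: 13 2-bromo-5-[(3-methylbut-2-en-1-yl)oxy]phenol
Conditions: K2CO3 (1.0 equiv), 12 (1.0 equiv), acetone, rt to 50 °C
Reagents that add atoms: none
Why: Williamson etherification takes place at the unhindered phenol para to bromine rather than at the more acidic but less nucleophilic bromine-flanked one; the bis-ether and the minor regioisomer are removed by chromatography.

Step 8
Reactants: 13 2-bromo-5-[(3-methylbut-2-en-1-yl)oxy]phenol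
Product: 14 4-bromo-6-(2-methylbut-3-en-2-yl)benzene-1,3-diol
Conditions: PhNEt2, 190 °C, Ar
Reagents that add atoms: none
Why: Aromatic Claisen rearrangement with allyl inversion turns the O-prenyl group into a C-1,1-dimethylallyl group at the less hindered ortho carbon (not the one between the two oxygens), the amine solvent suppressing acid-promoted cyclisation of the product.

Step 9
Reactants: 14 4-bromo-6-(2-methylbut-3-en-2-yl)benzene-1,3-diol
Product: 15 1-bromo-5-(2-methylbut-3-en-2-yl)-2,4-bis(triisopropylsilyloxy)benzene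
Conditions: TIPSOTf (2.5 equiv), 2,6-lutidine, CH2Cl2, 0 °C to rt
Reagents that add atoms: triisopropylsilyl trifluoromethanesulfonate, CC(C)[Si](C(C)C)(C(C)C)OS(=O)(=O)C(F)(F)F
Why: Silyl triflate silylation protects both phenols, including the one beside the quaternary carbon, so that the aryl bromide stays neutral and reactive toward oxidative addition in the coupling step.

Step 10
Reactants: 10 3-[3-{[(2R)-3,3-dimethyloxiran-2-yl]methyl}-2-(3-methylbut-2-en-1-yl)-4,5-bis(triisopropylsilyloxy)phenyl]propanal; 15 1-bromo-5-(2-methylbut-3-en-2-yl)-2,4-bis(triisopropylsilyloxy)benzene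
Product: 17 1-[5-(2-methylbut-3-en-2-yl)-2,4-bis(triisopropylsilyloxy)phenyl]-3-[3-{[(2R)-3,3-dimethyloxiran-2-yl]methyl}-2-(3-methylbut-2-en-1-yl)-4,5-bis(triisopropylsilyloxy)phenyl]propane, via N-unsubstituted hydrazone 16 (not isolated)
Conditions: N2H4·H2O (1.2 equiv), 4 Å MS, THF, rt; then 15 (1.5 equiv), Ni(cod)2 (10 mol %), PMe3 (20 mol %), K3PO4 (2 equiv), THF, 60 °C, Ar
Reagents that add atoms: hydrazine hydrate, NN.O (its two nitrogen atoms are carried only by intermediate 16 and leave as N2)
Why: Nickel-catalysed denitrogenative cross-coupling of an N-unsubstituted hydrazone with an aryl halide (Wolff–Kishner-type carbanion equivalent), in which zerovalent nickel adds to the C–Br bond of 15, the deprotonated hydrazone binds the divalent arylnickel species and C–C bond formation with loss of N2 turns the former aldehyde carbon into the benzylic CH2 of the tether; epoxide, alkenes and silyl ethers are inert to these weakly basic conditions.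

Step 11
Reactants: 17 the tetrakis(triisopropylsilyl) ether from step 10
Product: 18 4-[3-(3-{[(2R)-3,3-dimethyloxiran-2-yl]methyl}-4,5-dihydroxy-2-(3-methylbut-2-en-1-yl)phenyl)propyl]-6-(2-methylbut-3-en-2-yl)benzene-1,3-diol (target)
Conditions: Bu4NF (4.4 equiv), AcOH (4.4 equiv), THF, 0 °C to rt; pH 7 buffer work-up
Reagents that add atoms: none
Why: Fluoride desilylation buffered with acetic acid protonates each phenoxide as it forms, so the phenol next to the epoxide cannot open it by 5-exo attack and the epoxide, prenyl and 1,1-dimethylallyl groups are left untouched.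

## Compound list

1 | 4,5-dibromobenzene-1,2-diol | Oc1cc(Br)c(Br)cc1O | starting material
2 | tert-butyl 2-methylbut-3-en-2-yl carbonate | C=CC(C)(C)OC(=O)OC(C)(C)C | starting material
3 | 4,5-dibromo-2-[(2-methylbut-3-en-2-yl)oxy]phenol | C=CC(C)(C)Oc1cc(Br)c(Br)cc1O | intermediate
4 | 4,5-dibromo-3-(3-methylbut-2-en-1-yl)benzene-1,2-diol | CC(C)=CCc1c(O)c(O)cc(Br)c1Br | intermediate
5 | 1,2-dibromo-3-(3-methylbut-2-en-1-yl)-4,5-bis(triisopropylsilyloxy)benzene | CC(C)=CCc1c(O[Si](C(C)C)(C(C)C)C(C)C)c(O[Si](C(C)C)(C(C)C)C(C)C)cc(Br)c1Br | intermediate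
6 | (2R)-2-{[2,3-dibromo-5,6-bis(triisopropylsilyloxy)phenyl]methyl}-3,3-dimethyloxirane | Brc1cc(O[Si](C(C)C)(C(C)C)C(C)C)c(O[Si](C(C)C)(C(C)C)C(C)C)c(C[C@H]2OC2(C)C)c1Br | intermediate
7 | prop-2-en-1-ol (allyl alcohol) | C=CCO | starting material
8 | 3-[2-bromo-3-{[(2R)-3,3-dimethyloxiran-2-yl]methyl}-4,5-bis(triisopropylsilyloxy)phenyl]propanal | O=CCCc1cc(O[Si](C(C)C)(C(C)C)C(C)C)c(O[Si](C(C)C)(C(C)C)C(C)C)c(C[C@H]2OC2(C)C)c1Br | intermediate
9 | tributyl(3-methylbut-2-en-1-yl)stannane | CCCC[Sn](CCCC)(CCCC)CC=C(C)C | starting material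
10 | 3-[3-{[(2R)-3,3-dimethyloxiran-2-yl]methyl}-2-(3-methylbut-2-en-1-yl)-4,5-bis(triisopropylsilyloxy)phenyl]propanal | O=CCCc1cc(O[Si](C(C)C)(C(C)C)C(C)C)c(O[Si](C(C)C)(C(C)C)C(C)C)c(C[C@H]2OC2(C)C)c1CC=C(C)C | intermediate
11 | 4-bromobenzene-1,3-diol | Oc1ccc(Br)c(O)c1 | starting material
12 | 1-bromo-3-methylbut-2-ene (prenyl bromide) | CC(C)=CCBr | starting material
13 | 2-bromo-5-[(3-methylbut-2-en-1-yl)oxy]phenol | CC(C)=CCOc1ccc(Br)c(O)c1 | intermediate
14 | 4-bromo-6-(2-methylbut-3-en-2-yl)benzene-1,3-diol | C=CC(C)(C)c1cc(Br)c(O)cc1O | intermediate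
15 | 1-bromo-5-(2-methylbut-3-en-2-yl)-2,4-bis(triisopropylsilyloxy)benzene | C=CC(C)(C)c1cc(Br)c(O[Si](C(C)C)(C(C)C)C(C)C)cc1O[Si](C(C)C)(C(C)C)C(C)C | intermediate
16 | (E)-hydrazone (N-unsubstituted) of aldehyde 10 | N/N=C/CCc1cc(O[Si](C(C)C)(C(C)C)C(C)C)c(O[Si](C(C)C)(C(C)C)C(C)C)c(C[C@H]2OC2(C)C)c1CC=C(C)C | intermediate
17 | 1-[5-(2-methylbut-3-en-2-yl)-2,4-bis(triisopropylsilyloxy)phenyl]-3-[3-{[(2R)-3,3-dimethyloxiran-2-yl]methyl}-2-(3-methylbut-2-en-1-yl)-4,5-bis(triisopropylsilyloxy)phenyl]propane | C=CC(C)(C)c1cc(CCCc2cc(O[Si](C(C)C)(C(C)C)C(C)C)c(O[Si](C(C)C)(C(C)C)C(C)C)c(C[C@H]3OC3(C)C)c2CC=C(C)C)c(O[Si](C(C)C)(C(C)C)C(C)C)cc1O[Si](C(C)C)(C(C)C)C(C)C | intermediate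
18 | 4-[3-(3-{[(2R)-3,3-dimethyloxiran-2-yl]methyl}-4,5-dihydroxy-2-(3-methylbut-2-en-1-yl)phenyl)propyl]-6-(2-methylbut-3-en-2-yl)benzene-1,3-diol | C=CC(C)(C)c1cc(CCCc2cc(O)c(O)c(C[C@H]3OC3(C)C)c2CC=C(C)C)c(O)cc1O | target

## Step count and risks

Total step count: 11 (ring B half 6, ring A half 3, coupling 1, deprotection 1).

Longest linear sequence: 8 steps (1 → 3 → 4 → 5 → 6 → 8 → 10 → 17 → 18).

The three steps most likely to fail:

Step 10 (hydrazone–aryl bromide nickel coupling). The risks are Wolff–Kishner reduction of the hydrazone to a propyl group, azine formation, or slow oxidative addition beside the ortho silyloxy group. The fallback sets out from 10 and 15 and comes back at 17. It keeps the aldehyde carbon as the carbon that is joined to ring A but uses the metal-free reductive coupling of a sulfonylhydrazone with a boronic acid. Aldehyde 10 is condensed with TsNHNH2 (MeOH, rt) to give the N-tosylhydrazone of aldehyde 10 F1. Bromide 15 is converted by bromine–lithium exchange (t-BuLi, THF, −78 °C), B(OiPr)3 and aqueous NH4Cl into [5-(2-methylbut-3-en-2-yl)-2,4-bis(triisopropylsilyloxy)phenyl]boronic acid F2. Heating F1 with F2 and K2CO3 in dioxane at 110 °C (diazoalkane, boronate, 1,2-aryl shift, protodeboronation) gives 17.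

Step 5 (site-selective Heck reaction on the vicinal dibromide). The selectivity between the two bromides rests only on sterics and a modest electronic bias. The fallback replaces this by iodine-versus-bromine chemoselectivity; it sets out from 2, together with a second catalogue phenol, and comes back at 8. The sequence is:
- 4-bromo-2-hydroxybenzaldehyde F3 is iodinated para to the hydroxyl (NIS, MeCN) to give 4-bromo-2-hydroxy-5-iodobenzaldehyde F4.
- F4 is O-alkylated with 2 (Pd(PPh3)4, THF, 0 °C, where ionisation of the allylic carbonate outruns insertion into the aryl iodide) to give 4-bromo-5-iodo-2-[(2-methylbut-3-en-2-yl)oxy]benzaldehyde F5.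
- Claisen rearrangement (PhMe, 110 °C) gives 4-bromo-2-hydroxy-5-iodo-3-(3-methylbut-2-en-1-yl)benzaldehyde F6.
- Dakin oxidation (H2O2, NaOH, THF–H2O, 0 °C) gives 4-bromo-5-iodo-3-(3-methylbut-2-en-1-yl)benzene-1,2-diol F7.
- Silylation as in step 3 gives 2-bromo-1-iodo-3-(3-methylbut-2-en-1-yl)-4,5-bis(triisopropylsilyloxy)benzene F8.
- Shi epoxidation as in step 4 gives (2R)-2-{[2-bromo-3-iodo-5,6-bis(triisopropylsilyloxy)phenyl]methyl}-3,3-dimethyloxirane F9.
- A ligand-free Heck reaction of F9 with 7 (Pd(OAc)2, NaHCO3, Bu4NCl, DMF, 40 °C) takes place only at the C–I bond and gives 8.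

Step 6 (Stille prenylation of the doubly ortho-substituted bromide beside an aldehyde chain). The risks are slow coupling, linear-versus-branched prenyl transfer, or palladium-mediated cyclisation onto the aldehyde. The fallback sets out from 8 and comes back at 10, building the prenyl group in two stages. Bromide 8 is coupled with allyltributylstannane (Pd(PPh3)4, PhMe, 100 °C), a faster transfer with no regiochemical question, to give 3-[2-allyl-3-{[(2R)-3,3-dimethyloxiran-2-yl]methyl}-4,5-bis(triisopropylsilyloxy)phenyl]propanal F10. Cross-metathesis of F10 with 2-methylbut-2-ene (second-generation Grubbs catalyst, CH2Cl2, 40 °C) converts the allyl group into the prenyl group and gives 10.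

## Further compounds

F1 | step 10 | N-tosylhydrazone of aldehyde 10 | Cc1ccc(cc1)S(=O)(=O)N/N=C/CCc1cc(O[Si](C(C)C)(C(C)C)C(C)C)c(O[Si](C(C)C)(C(C)C)C(C)C)c(C[C@H]2OC2(C)C)c1CC=C(C)C
F2 | step 10 | [5-(2-methylbut-3-en-2-yl)-2,4-bis(triisopropylsilyloxy)phenyl]boronic acid | C=CC(C)(C)c1cc(B(O)O)c(O[Si](C(C)C)(C(C)C)C(C)C)cc1O[Si](C(C)C)(C(C)C)C(C)C
F3 | step 5 | 4-bromo-2-hydroxybenzaldehyde | O=Cc1ccc(Br)cc1O
F4 | step 5 | 4-bromo-2-hydroxy-5-iodobenzaldehyde | O=Cc1cc(I)c(Br)cc1O
F5 | step 5 | 4-bromo-5-iodo-2-[(2-methylbut-3-en-2-yl)oxy]benzaldehyde | C=CC(C)(C)Oc1cc(Br)c(I)cc1C=O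
F6 | step 5 | 4-bromo-2-hydroxy-5-iodo-3-(3-methylbut-2-en-1-yl)benzaldehyde | CC(C)=CCc1c(O)c(C=O)cc(I)c1Br
F7 | step 5 | 4-bromo-5-iodo-3-(3-methylbut-2-en-1-yl)benzene-1,2-diol | CC(C)=CCc1c(O)c(O)cc(I)c1Br
F8 | step 5 | 2-bromo-1-iodo-3-(3-methylbut-2-en-1-yl)-4,5-bis(triisopropylsilyloxy)benzene | CC(C)=CCc1c(O[Si](C(C)C)(C(C)C)C(C)C)c(O[Si](C(C)C)(C(C)C)C(C)C)cc(I)c1Br
F9 | step 5 | (2R)-2-{[2-bromo-3-iodo-5,6-bis(triisopropylsilyloxy)phenyl]methyl}-3,3-dimethyloxirane | Ic1cc(O[Si](C(C)C)(C(C)C)C(C)C)c(O[Si](C(C)C)(C(C)C)C(C)C)c(C[C@H]2OC2(C)C)c1Br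
F10 | step 6 | 3-[2-allyl-3-{[(2R)-3,3-dimethyloxiran-2-yl]methyl}-4,5-bis(triisopropylsilyloxy)phenyl]propanal | O=CCCc1cc(O[Si](C(C)C)(C(C)C)C(C)C)c(O[Si](C(C)C)(C(C)C)C(C)C)c(C[C@H]2OC2(C)C)c1CC=C
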